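**Retrosynthetic overview**

1. C6–C7 is made last: the (E)-vinylsilane **16** adds to a cyclic peroxycarbenium ion released from the bicyclic peroxy-lactone **9**; this sets C6 and frees the CO2H in the same step.
2. **9** comes from Baeyer–Villiger oxidation of the 2,3-dioxabicyclo[2.2.2]octanone **8**, which comes from singlet-oxygen [4+2] addition to the silyloxydiene **6**; the 1,2-dioxane ring forms here and C3/C6 are relayed from C4.
3. **6** comes from (S)-4-ethylcyclohex-2-enone **4**. Key step: Birch dearomatization of 4-ethylanisole, then enantioselective 1,3-H shift of the achiral β,γ-enone. The six arene carbons become C1–C6, and the C–OMe carbon becomes the carboxyl.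
4. Side chain **16**: Johnson–Claisen chirality transfer sets C10; ethylcupration of a terminal alkyne sets the (E)-C7=C8 bond.
5. Ring order: carbocycle (from the arene), then the 1,2-dioxane as a bridging endoperoxide, then the carbocycle is excised (Baeyer–Villiger, then C–O ionization).

Assumption: catalyst and ligand enantiomers are those that give the stated configurations; intermediates **2**, **7** and **13** are carried forward crude, but each transformation is counted as its own step.

---

**Step 1**
Reactants: **1** 4-ethylanisole
Product: **2** 4-ethyl-1-methoxycyclohexa-1,4-diene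
Conditions: Li, NH3(l), THF, t-BuOH, −78 → −33 °C; NH4Cl quench; extract, used crude
Reagents that add atoms: none
Why: Birch reduction of a 4-alkylanisole leaves the enol ether and the alkyl-substituted alkene as the two isolated double bonds (1,4-diene with OMe and Et on sp2 carbons), which breaks the aromaticity.

**Step 2**
Reactants: **2** 4-ethyl-1-methoxycyclohexa-1,4-diene
Product: **3** 4-ethylcyclohex-3-en-1-one
Conditions: (CO2H)2·2H2O, MeOH/H2O, rt
Reagents that add atoms: water, O (carbonyl oxygen; OMe leaves as MeOH)
Why: Mild enol-ether hydrolysis with oxalic acid gives the β,γ-unsaturated ketone without conjugating the alkene (standard anisole → cyclohex-3-enone sequence).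

**Step 3**
Reactants: **3** 4-ethylcyclohex-3-en-1-one
Product: **4** (S)-4-ethylcyclohex-2-en-1-one
Conditions: cinchona-derived primary–tertiary diamine (9-amino-9-deoxy-epi-cinchona type, 10 mol %; pseudo-enantiomer giving S), carboxylic acid co-catalyst (20 mol %), PhMe, −25 °C
Reagents that add atoms: none
Why: Enantioselective olefin isomerization by iminium/dienamine proton-transfer catalysis, a known reaction of anisole-derived cyclohex-3-enones; face-selective γ-protonation of the dienamine turns the achiral enone into the C4 stereocentre (future C4 of the target).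

**Step 4**
Reactants: **4** (S)-4-ethylcyclohex-2-en-1-one
Product: **5** (4S,6RS)-4,6-diethylcyclohex-2-en-1-one
Conditions: LDA, THF, −78 °C; EtI, DMPU, −78 → −30 °C
Reagents that add atoms: iodoethane, CCI
Why: Kinetic α′-enolate alkylation; the cross-conjugated enolate does not involve C4–H, and the C6 configuration is irrelevant because it is erased in Step 5.

**Step 5**
Reactants: **5** (4S,6RS)-4,6-diethylcyclohex-2-en-1-one
Product: **6** tert-butyl{[(4S)-2,4-diethylcyclohexa-1,5-dien-1-yl]oxy}dimethylsilane (cross-conjugated 2-silyloxy-1,3-diene)
Conditions: LDA, THF, −78 °C; TBSOTf, −78 → 0 °C; non-aqueous work-up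
Reagents that add atoms: TBSOTf, CC(C)(C)[Si](C)(C)OS(=O)(=O)C(F)(F)F
Why: Kinetic α′-deprotonation and O-silylation give the tetrasubstituted enol ether, placing the ethyl-bearing carbon at a diene terminus; the bulky TBS group is chosen to suppress silyl-transfer ene reactions in Step 6.

**Step 6**
Reactants: **6** silyloxydiene
Product: **7** tert-butyl{[(1R,4S,7S)-4,7-diethyl-2,3-dioxabicyclo[2.2.2]oct-5-en-5-yl]oxy}dimethylsilane (endoperoxide silyl enol ether)
Conditions: O2, hν (white LED), TPP (1 mol %), CH2Cl2, −78 °C; concentrated cold, used crude
Reagents that add atoms: dioxygen, O=O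
Why: Singlet-oxygen [4+2] cycloaddition to a cyclohexa-1,3-diene delivers both C–O bonds suprafacially on the face anti to the ethyl group on the adjacent sp3 carbon, which sets the future C3 and C6 oxygen stereocentres relative to C4. Expected anti:syn is only about 2–4:1 (from 5-alkylcyclohexadiene analogies), so the minor syn adduct is removed after Step 7.

**Step 7**
Reactants: **7** endoperoxide silyl enol ether
Product: **8** (1S,4S,7S)-4,7-diethyl-2,3-dioxabicyclo[2.2.2]octan-5-one
Conditions: HF·pyridine, pyridine/THF, −40 → 0 °C; chromatography to remove the syn diastereomer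
Reagents that add atoms: none
Why: Mildly acidic fluoride desilylation unmasks the ketone by C-protonation of the enol ether at the CH2 position, so no stereocentre is touched; the absence of base avoids β-elimination and Kornblum–DeLaMare cleavage of the peroxide.

**Step 8**
Reactants: **8** bicyclic peroxy-ketone
Product: **9** (1S,5S,9S)-1,9-diethyl-2,6,7-trioxabicyclo[3.2.2]nonan-3-one (lactone whose C1 is an acyloxy peroxyketal)
Conditions: mCPBA, NaHCO3 (s), CH2Cl2, 0 °C; used crude or after rapid filtration
Reagents that add atoms: mCPBA, OOC(=O)c1cccc(Cl)c1
Why: Baeyer–Villiger oxidation; the tertiary, peroxy-substituted bridgehead carbon migrates with retention in preference to CH2, so oxygen is inserted between the carbonyl (future C1) and future C6. Peracids do not attack dialkyl peroxides, and the solid buffer avoids E1cB opening of the peroxy ketone. This substrate class is untested.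

**Step 9**
Reactants: **10** (E)-pent-2-enal
Product: **11** (R,E)-hept-4-en-3-ol
Conditions: Et2Zn, (+)-DAIB or (+)-MIB (3 mol %), toluene/hexane, 0 °C
Reagents that add atoms: diethylzinc, CC[Zn]CC
Why: Amino-alcohol-catalysed enantioselective diethylzinc addition to an enal; the ligand enantiomer is chosen to give the R carbinol.

**Step 10**
Reactants: **11** (R,E)-hept-4-en-3-ol
Product: **12** ethyl (3R,4E)-3-ethylhept-4-enoate
Conditions: MeC(OEt)3, EtCO2H (cat.), 140 °C, with removal of EtOH
Reagents that add atoms: triethyl orthoacetate, CC(OCC)(OCC)OCC
Why: Johnson–Claisen rearrangement through a chair transition state with the carbinol ethyl equatorial gives the E-alkene with suprafacial 1,3-chirality transfer, setting C10 (R).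

**Step 11**
Reactants: **12** ethyl (3R,4E)-3-ethylhept-4-enoate
Product: **13** (3R,4E)-3-ethylhept-4-enal
Conditions: DIBAL-H (1.05 equiv), CH2Cl2, −78 °C; Rochelle-salt work-up; concentrated cold and used directly
Reagents that add atoms: none
Why: Low-temperature DIBAL half-reduction of the ester stops at the aldehyde through the stable tetrahedral aluminate; the stereocentre is β to the carbonyl and cannot epimerize.

**Step 12**
Reactants: **13** (3R,4E)-3-ethylhept-4-enal
Product: **14** (4R,5E)-4-ethyloct-5-en-1-yne
Conditions: Ohira–Bestmann reagent, K2CO3, MeOH, 0 °C → rt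
Reagents that add atoms: dimethyl (1-diazo-2-oxopropyl)phosphonate, CC(=O)C(=[N+]=[N-])P(=O)(OC)OC (supplies the terminal alkyne carbon)
Why: Seyferth–Gilbert (Ohira–Bestmann) homologation converts the aldehyde into the terminal alkyne under mild carbonate conditions that leave the β-stereocentre and the E-alkene untouched. The product is volatile and is carried forward in solution.

**Step 13**
Reactants: **14** (4R,5E)-4-ethyloct-5-en-1-yne
Product: **15** (1E,4R,5E)-2,4-diethyl-1-iodoocta-1,5-diene
Conditions: EtMgBr, CuBr·SMe2, Et2O/Me2S, −45 → −25 °C; then I2, −50 → 0 °C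
Reagents that add atoms: ethylmagnesium bromide, CC[Mg]Br; iodine, II
Why: Normant syn-carbocupration of a terminal alkyne puts Et on the internal carbon and Cu on the terminal carbon cis to it; iodinolysis with retention fixes the (E)-trisubstituted alkene geometry.

**Step 14**
Reactants: **15** vinyl iodide
Product: **16** [(1E,4R,5E)-2,4-diethylocta-1,5-dien-1-yl]trimethylsilane
Conditions: t-BuLi (2.1 equiv), Et2O, −78 °C; TMSCl, → rt
Reagents that add atoms: chlorotrimethylsilane, C[Si](C)(C)Cl
Why: Li–I exchange and silylation proceed with retention of alkene geometry, giving a peroxide-compatible alkenyl nucleophile.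

**Step 15**
Reactants: **9** bicyclic peroxy-lactone; **16** vinylsilane (2 equiv)
Product: **17** Plakortide N, 2-[(3S,4S,6R)-4,6-diethyl-6-[(1E,4R,5E)-2,4-diethylocta-1,5-dien-1-yl]-1,2-dioxan-3-yl]acetic acid
Conditions: TMSOTf (0.3–1.0 equiv), 2,6-di-tert-butyl-4-methylpyridine (cat.), CH2Cl2, −78 °C, short reaction time; cold pH 7 quench, then pH 4 aqueous work-up
Reagents that add atoms: none (16 is a reactant; work-up only replaces Me3Si on the carboxyl by H)
Why: Proposed new method: silylation of the lactone carbonyl ionizes the C6–O(acyl) bond of the acyloxy peroxyketal, giving a 1,2-dioxan-3-ylium (peroxycarbenium) ion with a pendant silyl ester. The 2,2-dialkyl vinylsilane attacks through its silicon-bearing carbon to give a tertiary β-silyl cation, which loses Me3Si+ with retention of the E geometry and regenerates TMSOTf. Attack is axial on the half-chair with the C4 ethyl pseudo-equatorial, on the face opposite the departed carboxylate arm, so the alkenyl group ends up trans to C4-Et and to C3-CH2CO2H (6R). Closest known reaction types are Lewis-acid substitution of peroxyketals and 3-alkoxy-1,2-dioxolanes by allylsilanes and silyl ketene acetals via peroxycarbenium ions, ipso-substitution of vinylsilanes by oxocarbenium ions, and axial-attack selectivity in six-membered oxocarbenium ions.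

---

**Compound list**

1 | 4-ethylanisole | CCc1ccc(OC)cc1 | starting material
2 | 4-ethyl-1-methoxycyclohexa-1,4-diene | CCC1=CCC(OC)=CC1 | intermediate
3 | 4-ethylcyclohex-3-en-1-one | CCC1=CCC(=O)CC1 | intermediate
4 | (S)-4-ethylcyclohex-2-en-1-one | O=C1C=C[C@@H](CC)CC1 | intermediate
5 | (4S,6RS)-4,6-diethylcyclohex-2-en-1-one | O=C1C=C[C@@H](CC)CC1CC | intermediate
6 | tert-butyl{[(4S)-2,4-diethylcyclohexa-1,5-dien-1-yl]oxy}dimethylsilane | CCC1=C(O[Si](C)(C)C(C)(C)C)C=C[C@@H](CC)C1 | intermediate
7 | tert-butyl{[(1R,4S,7S)-4,7-diethyl-2,3-dioxabicyclo[2.2.2]oct-5-en-5-yl]oxy}dimethylsilane (same spatial arrangement as 8; the C1 descriptor changes only through CIP priorities) | CC[C@H]1C[C@]2(CC)OO[C@H]1C=C2O[Si](C)(C)C(C)(C)C | intermediate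
8 | (1S,4S,7S)-4,7-diethyl-2,3-dioxabicyclo[2.2.2]octan-5-one | CC[C@H]1C[C@]2(CC)OO[C@H]1CC2=O | intermediate
9 | (1S,5S,9S)-1,9-diethyl-2,6,7-trioxabicyclo[3.2.2]nonan-3-one | CC[C@H]1C[C@]2(CC)OO[C@H]1CC(=O)O2 | intermediate
10 | (E)-pent-2-enal | CC/C=C/C=O | starting material
11 | (R,E)-hept-4-en-3-ol | CC[C@@H](O)/C=C/CC | intermediate
12 | ethyl (3R,4E)-3-ethylhept-4-enoate | CC/C=C/[C@H](CC)CC(=O)OCC | intermediate
13 | (3R,4E)-3-ethylhept-4-enal | CC/C=C/[C@H](CC)CC=O | intermediate
14 | (4R,5E)-4-ethyloct-5-en-1-yne | CC/C=C/[C@H](CC)CC#C | intermediate
15 | (1E,4R,5E)-2,4-diethyl-1-iodoocta-1,5-diene | CC/C=C/[C@H](CC)C/C(CC)=C/I | intermediate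
16 | [(1E,4R,5E)-2,4-diethylocta-1,5-dien-1-yl]trimethylsilane | CC/C=C/[C@H](CC)C/C(CC)=C/[Si](C)(C)C | intermediate
17 | Plakortide N | CC/C=C/[C@H](CC)C/C(=C/[C@@]1(CC)C[C@H](CC)[C@H](CC(=O)O)OO1)CC | target

---

**Totals**

- Total steps: 15 (core 8, side chain 6, coupling 1).
- Longest linear sequence: 9 (Steps 1–8, then 15).

**Three steps most likely to fail, with fallbacks**

1. **Step 15 (peroxycarbenium / vinylsilane coupling).** The nucleophile class is untested on peroxycarbenium ions, and the product's tertiary allylic C–O bond may re-ionize under the Lewis acid. Fallback: form C6–C7 before any peroxide exists. Ozonolyse the enol-ether C=C of **6** to the (Z)-keto-enoate, add the alkenyl-lithium/cerium from **15** to the ethyl ketone, perhydrolyse the tertiary allylic alcohol (H2O2/acid), and close the dioxane by base-mediated 6-exo peroxy-Michael addition. This gives C6/C3 epimers that must be separated.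

2. **Step 6 (photooxygenation).** Facial selectivity may be modest, silyl-ene or H-ene pathways may compete, and the adduct is labile. Fallback: introduce O2 through the enolate. Oxygenate the lithium α′-enolate of **5** (O2, −78 °C) to the α′-hydroperoxy enone, where attack trans to the C4 ethyl is expected, then close to **8** by transannular peroxy-Michael addition (amine, CF3CH2OH).

3. **Step 8 (Baeyer–Villiger on the peroxy ketone).** Retro-oxa-Michael opening of **8** may compete, and the acyloxy peroxyketal **9** is sensitive. Fallback: bypass **8** and **9**. Ozonolyse **6** in MeOH, which gives the C1 ester and a C6 methoxy-hydroperoxide directly, then close by amine-catalysed peroxy-Michael addition to the 6-methoxy-1,2-dioxane-3-acetate. Its OMe serves as the leaving group in the coupling step, followed by LiOH saponification. C3 is no longer locked by a bicycle in this variant, so epimers would have to be separated.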